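**Plan**

Numbering: ring B (phenol half) is C1 (CO2Me), C2 (OMe), C3 (Me), C4 (O-acyl), C5 (Me), C6 (Me). Ring A (acid half) is C1' (C=O), C2' (OMe), C3' (Me), C4' (OH), C5' (Cl), C6' (Me).
Cuts: first the depside bond O4–C(=O), with O4' masked as a benzyl ether, then the ring B bonds C3–C4 and C5–C6. Ring A is kept whole, and its Cl, OMe and acid functions are traced back to methyl atratate.
Enabling feature: ring B carbons C3(Me), C2(OMe), C1(CO2Me) and C6(Me) carry the substituent pattern of C3, C4, C5 and C6 of a 2-pyrone. The remaining pair C4(O)–C5(Me) is propyne oxygenated at C1, and O4 lies para to the ester, the orientation a 5-carboxylated pyrone imposes on a polarised alkyne.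
Forward order: the pyrone is built from methylmalonyl dichloride and methyl acetoacetate and O-methylated. Cycloaddition with the silyl ynol ether and loss of CO2 turn it into carbocyclic ring B. Desilylation, esterification with the ring A acid and debenzylation follow.
Stereochemistry: the target has no stereocentre and no configured double bond. The two bridgehead centres of the transient cycloadduct are erased on aromatisation, so only regiochemistry needs control.

Key step: step 5

**Step 1**
Reactants: 1 methylmalonic acid
Product: 2 methylmalonyl dichloride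
Conditions: SOCl2 (3 equiv), DMF (cat.), 55 °C; distillation
Reagents that add atoms: thionyl chloride, O=S(Cl)Cl
Why: Acid chloride formation with thionyl chloride under DMF catalysis is the standard preparation of malonyl dichlorides, and the moderate bath temperature stays below the decarboxylation range of the diacid.

**Step 2**
Reactants: 2 methylmalonyl dichloride; 3 methyl acetoacetate
Product: 5 methyl 4-hydroxy-2,5-dimethyl-6-oxo-6H-pyran-3-carboxylate, via acyclic keto acid chloride 4 (not isolated)
Conditions: PhMe, 80 °C, N2 sweep (HCl driven off)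
Reagents that add atoms: none
Why: Double acylation of the β-keto ester (C-acylation at the central carbon, then six-membered lactonisation through the ketone enol oxygen) is the classical malonyl dichloride route to 4-hydroxy-2-pyrone-5-carboxylates, and either order of the two acylations leads to the same ring.

**Step 3**
Reactants: 5 methyl 4-hydroxy-2,5-dimethyl-6-oxo-6H-pyran-3-carboxylate
Product: 6 methyl 4-methoxy-2,5-dimethyl-6-oxo-6H-pyran-3-carboxylate
Conditions: Me2SO4, K2CO3, acetone, reflux
Reagents that add atoms: dimethyl sulfate, COS(=O)(=O)OC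
Why: Williamson-type O-alkylation of the acidic vinylogous acid with the hard electrophile dimethyl sulfate is the usual entry to 4-methoxy-2-pyrones and disfavours both C3-methylation and formation of the 2-methoxy-4-pyrone isomer.

**Step 4**
Reactants: 7 propyne
Product: 10 triisopropyl(prop-1-yn-1-yloxy)silane, via prop-1-ynyllithium 8 (not isolated), via lithium prop-1-yn-1-olate 9 (not isolated)
Conditions: n-BuLi, THF, −78 °C; t-BuOOLi [from t-BuOOH + LiN(SiMe3)2, THF, −78 °C], −78 → 0 °C; i-Pr3SiOTf, −78 → 0 °C
Reagents that add atoms: tert-butyl hydroperoxide, CC(C)(C)OO; triisopropylsilyl trifluoromethanesulfonate, CC(C)[Si](OS(=O)(=O)C(F)(F)F)(C(C)C)C(C)C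
Why: Electrophilic oxygenation of a lithium acetylide by lithium tert-butyl peroxide gives the ynolate, and the bulky silyl triflate traps it on oxygen rather than on carbon, which is the established acetylide oxidation/O-silylation route to silyl ynol ethers.

**Step 5**
Reactants: 6 methyl 4-methoxy-2,5-dimethyl-6-oxo-6H-pyran-3-carboxylate; 10 triisopropyl(prop-1-yn-1-yloxy)silane
Product: 12 methyl 2-methoxy-3,5,6-trimethyl-4-(triisopropylsilyloxy)benzoate, via bridged bicyclic lactone 11 (not isolated)
Conditions: HNTf2 (10 mol %), ClCH2CH2Cl, 10 (2 equiv, slow addition), 0 → 60 °C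
Reagents that add atoms: none
Why: HNTf2, acting directly and through the i-Pr3SiNTf2 it generates from 10, binds the lactone carbonyl of 6 and gives it pyrylium character; C2 and C4 of that cation are quenched by their oxygen donors, which leaves C6, also β to the C5 ester, as the electrophilic terminus. The nucleophilic methyl-bearing carbon of 10 bonds to pyrone C6 (ring B bond C5–C6), and the silyl ketenium carbon so formed is captured by pyrone C3, the nucleophilic end of the C3=C4(OMe) enol ether (ring B bond C3–C4), which amounts to an asynchronous inverse-electron-demand Diels–Alder reaction. Ring B is thus closed intermolecularly in the [4+2] mode as the cyclohexadiene part of the 2-oxabicyclo[2.2.2]octadienone 11, and a retro-[4+2] loss of CO2 then aromatises it irreversibly without any oxidant. The closest known reaction type is the cycloaddition of ester-bearing 2-pyrones with ynamines, ynol ethers and siloxy alkynes followed by CO2 extrusion, run thermally or under Brønsted or Lewis acid catalysis; a pyrone substituted at all four carbons is only a more hindered member of that class. The two quaternary bridgehead centres of 11 form as a racemate whose relative configuration is dictated by the bicycle, and both disappear with CO2, so no stereocontrol is called for. What the step needs is regioselectivity and [4+2] rather than [2+2] closure: the first is secured by the matched polarisation of both partners (C5 ester and ring oxygen at C6, 4-OMe at C3, silyloxy group on the alkyne), the second by the strain-free six-membered closure and by the CO2 loss that drains reversible adducts, while the triisopropylsilyl group, unlike an alkyl group, offers no retro-ene path to a ketene.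

**Step 6**
Reactants: 12 methyl 2-methoxy-3,5,6-trimethyl-4-(triisopropylsilyloxy)benzoate
Product: 13 methyl 4-hydroxy-2-methoxy-3,5,6-trimethylbenzoate
Conditions: Bu4NF, AcOH, THF, 0 °C
Reagents that add atoms: none
Why: Fluoride-induced cleavage of an aryl silyl ether is fast even between two ortho methyl groups because phenoxide is a good leaving group from silicon, and the acetic acid buffer protects the methyl ester.

**Step 7**
Reactants: 14 methyl atratate (methyl 2,4-dihydroxy-3,6-dimethylbenzoate)
Product: 15 methyl 5-chloro-2,4-dihydroxy-3,6-dimethylbenzoate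
Conditions: SO2Cl2 (1.05 equiv), CH2Cl2–Et2O, 0 °C → rt
Reagents that add atoms: sulfuryl chloride, O=S(=O)(Cl)Cl
Why: In this electrophilic aromatic chlorination C5 is the only unsubstituted ring carbon and lies ortho to the 4-OH and para to the 2-OH, so one equivalent of reagent can substitute only there.

**Step 8**
Reactants: 15 methyl 5-chloro-2,4-dihydroxy-3,6-dimethylbenzoate
Product: 16 methyl 4-(benzyloxy)-5-chloro-2-hydroxy-3,6-dimethylbenzoate
Conditions: BnBr (1.05 equiv), K2CO3, acetone, reflux
Reagents that add atoms: benzyl bromide, BrCc1ccccc1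
Why: The Williamson etherification should pick the 4-OH, which is acidified by the neighbouring chlorine, because the 2-OH is tied up in a hydrogen bond to the ester carbonyl, the customary differentiation in orsellinate-type esters.

**Step 9**
Reactants: 16 methyl 4-(benzyloxy)-5-chloro-2-hydroxy-3,6-dimethylbenzoate
Product: 17 methyl 4-(benzyloxy)-5-chloro-2-methoxy-3,6-dimethylbenzoate
Conditions: MeI (excess), K2CO3, DMF, 50 °C
Reagents that add atoms: iodomethane, CI
Why: Williamson methylation of the one remaining, chelated phenol proceeds under more forcing polar aprotic conditions, and no other nucleophilic site is left in the molecule.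

**Step 10**
Reactants: 17 methyl 4-(benzyloxy)-5-chloro-2-methoxy-3,6-dimethylbenzoate
Product: 18 4-(benzyloxy)-5-chloro-2-methoxy-3,6-dimethylbenzoic acid
Conditions: KOH, DMSO–H2O, 100 °C; then aq. HCl
Reagents that add atoms: potassium hydroxide, [K+].[OH-]
Why: Saponification of a di-ortho-substituted methyl benzoate calls for poorly solvated hydroxide in hot aqueous DMSO, conditions under which the ethers and the chloride on the electron-rich ring are inert.

**Step 11**
Reactants: 18 4-(benzyloxy)-5-chloro-2-methoxy-3,6-dimethylbenzoic acid; 13 methyl 4-hydroxy-2-methoxy-3,5,6-trimethylbenzoate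
Product: 20 methyl 4-{[4-(benzyloxy)-5-chloro-2-methoxy-3,6-dimethylbenzoyl]oxy}-2-methoxy-3,5,6-trimethylbenzoate, via mixed trifluoroacetic anhydride 19 (not isolated)
Conditions: (CF3CO)2O, PhMe, rt
Reagents that add atoms: none
Why: In this trifluoroacetic anhydride-mediated esterification, the standard depside coupling, the mixed anhydride of an electron-rich 2,6-disubstituted benzoic acid ionises easily to a linear acylium ion that escapes the steric blockade and acylates even a phenol between two methyl groups.

**Step 12**
Reactants: 20 methyl 4-{[4-(benzyloxy)-5-chloro-2-methoxy-3,6-dimethylbenzoyl]oxy}-2-methoxy-3,5,6-trimethylbenzoate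
Product: 21 methyl 4-[(5-chloro-4-hydroxy-2-methoxy-3,6-dimethylbenzoyl)oxy]-2-methoxy-3,5,6-trimethylbenzoate (CNP0192286.0)
Conditions: H2 (1 atm), Pd/C (10 wt %), EtOAc, rt, stopped at full conversion
Reagents that add atoms: none
Why: Catalytic hydrogenolysis of a benzyl aryl ether in a neutral, base-free aprotic medium should outrun reduction of the flanked aryl chloride and leaves both esters untouched, as is usual in closing chlorinated depside syntheses.

**Compound list**

1 | methylmalonic acid | CC(C(=O)O)C(=O)O | starting material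
2 | methylmalonyl dichloride (2-methylpropanedioyl dichloride) | CC(C(=O)Cl)C(=O)Cl | intermediate
3 | methyl acetoacetate | COC(=O)CC(C)=O | starting material
4 | methyl 2-acetyl-5-chloro-4-methyl-3,5-dioxopentanoate (formed in the flask; labile epimers and enol forms) | COC(=O)C(C(C)=O)C(=O)C(C)C(=O)Cl | intermediate
5 | methyl 4-hydroxy-2,5-dimethyl-6-oxo-6H-pyran-3-carboxylate (2-pyrone numbering: 3-Me, 4-OH, 5-CO2Me, 6-Me) | COC(=O)C1=C(C)OC(=O)C(C)=C1O | intermediate
6 | methyl 4-methoxy-2,5-dimethyl-6-oxo-6H-pyran-3-carboxylate (2-pyrone numbering: 3-Me, 4-OMe, 5-CO2Me, 6-Me) | COC(=O)C1=C(C)OC(=O)C(C)=C1OC | intermediate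
7 | propyne | CC#C | starting material
8 | prop-1-ynyllithium (formed in the flask) | [Li]C#CC | intermediate
9 | lithium prop-1-yn-1-olate (formed in the flask) | CC#C[O-].[Li+] | intermediate
10 | triisopropyl(prop-1-yn-1-yloxy)silane | CC#CO[Si](C(C)C)(C(C)C)C(C)C | intermediate
11 | methyl 5-methoxy-1,4,7-trimethyl-3-oxo-8-(triisopropylsilyloxy)-2-oxabicyclo[2.2.2]octa-5,7-diene-6-carboxylate (formed in the flask; racemic, one enantiomer drawn) | C[C@@]12OC(=O)[C@@](C)(C(OC)=C1C(=O)OC)C(O[Si](C(C)C)(C(C)C)C(C)C)=C2C | intermediate
12 | methyl 2-methoxy-3,5,6-trimethyl-4-(triisopropylsilyloxy)benzoate | COC(=O)c1c(C)c(C)c(O[Si](C(C)C)(C(C)C)C(C)C)c(C)c1OC | intermediate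
13 | methyl 4-hydroxy-2-methoxy-3,5,6-trimethylbenzoate | COC(=O)c1c(C)c(C)c(O)c(C)c1OC | intermediate
14 | methyl atratate (methyl 2,4-dihydroxy-3,6-dimethylbenzoate) | COC(=O)c1c(C)cc(O)c(C)c1O | starting material
15 | methyl 5-chloro-2,4-dihydroxy-3,6-dimethylbenzoate | COC(=O)c1c(C)c(Cl)c(O)c(C)c1O | intermediate
16 | methyl 4-(benzyloxy)-5-chloro-2-hydroxy-3,6-dimethylbenzoate | COC(=O)c1c(C)c(Cl)c(OCc2ccccc2)c(C)c1O | intermediate
17 | methyl 4-(benzyloxy)-5-chloro-2-methoxy-3,6-dimethylbenzoate | COC(=O)c1c(C)c(Cl)c(OCc2ccccc2)c(C)c1OC | intermediate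
18 | 4-(benzyloxy)-5-chloro-2-methoxy-3,6-dimethylbenzoic acid | OC(=O)c1c(C)c(Cl)c(OCc2ccccc2)c(C)c1OC | intermediate
19 | 4-(benzyloxy)-5-chloro-2-methoxy-3,6-dimethylbenzoic trifluoroacetic anhydride (formed in the flask) | O=C(OC(=O)C(F)(F)F)c1c(C)c(Cl)c(OCc2ccccc2)c(C)c1OC | intermediate
20 | methyl 4-{[4-(benzyloxy)-5-chloro-2-methoxy-3,6-dimethylbenzoyl]oxy}-2-methoxy-3,5,6-trimethylbenzoate | COC(=O)c1c(C)c(C)c(OC(=O)c2c(C)c(Cl)c(OCc3ccccc3)c(C)c2OC)c(C)c1OC | intermediate
21 | methyl 4-[(5-chloro-4-hydroxy-2-methoxy-3,6-dimethylbenzoyl)oxy]-2-methoxy-3,5,6-trimethylbenzoate (CNP0192286.0) | COC(=O)c1c(C)c(C)c(OC(=O)c2c(C)c(Cl)c(O)c(C)c2OC)c(C)c1OC | target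

**Step count**

Total step count: 12.
Longest linear sequence: 7 steps (1, 2, 3, 5, 6, 11, 12).

**Steps most likely to fail**

**Step 5.** The cycloaddition may be sluggish or may not occur. Both bonding termini of the pyrone carry methyl groups, and the 4-methoxy group lowers its electron demand. Acid-induced oligomerisation or hydrolysis of the siloxy alkyne, or a four-membered closure, could then outrun the [4+2] event.

The fallback gives up the cycloaddition and reaches ring B by substitution on a purchased arene. It sets out from 14 and comes back at 13. Rieche formylation of 14 (Cl2CHOMe, TiCl4, CH2Cl2, 0 °C) at its only free ring carbon should give methyl 5-formyl-2,4-dihydroxy-3,6-dimethylbenzoate F1. Hydrogenation of this ortho-hydroxy aldehyde over Pd/C in acetic acid takes the formyl group down to methyl and gives methyl 2,4-dihydroxy-3,5,6-trimethylbenzoate F2. Benzyl bromide and K2CO3 in acetone etherify the non-chelated 4-OH to methyl 4-(benzyloxy)-2-hydroxy-3,5,6-trimethylbenzoate F3. MeI and K2CO3 in DMF give methyl 4-(benzyloxy)-2-methoxy-3,5,6-trimethylbenzoate F4, and hydrogenolysis (H2, Pd/C, EtOAc) delivers 13.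

**Step 2.** Loss of HCl from the dichloride to a chlorocarbonyl ketene may be followed by self-condensation. Alternatively, acylation may stall at an O-acyl stage. Either process would erode ring formation.

The fallback separates the two acylations by using a malonyl unit with a single acid chloride. It sets out from 3 and comes back at 5. Dimethyl methylmalonate is half-saponified (KOH, 1 equiv, MeOH) to racemic 3-methoxy-2-methyl-3-oxopropanoic acid F5. SOCl2 converts this into racemic methyl 3-chloro-2-methyl-3-oxopropanoate F6. The magnesium enolate of 3 (MgCl2, pyridine, CH2Cl2, 0 °C) is C-acylated by F6 to dimethyl 2-acetyl-4-methyl-3-oxopentanedioate F7. DBU in refluxing toluene then closes the enol oxygen of the acetyl group onto the distal ester with loss of methanol, giving 5.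

**Step 12.** Hydrodechlorination at C5' may compete with the slow hydrogenolysis of a benzyl ether that is flanked by chlorine and methyl.

The fallback removes chlorine from the hydrogenolysis by installing it last. It sets out from 14, uses 13 as coupling partner and comes back at 21. Benzyl bromide and K2CO3 convert 14 into methyl 4-(benzyloxy)-2-hydroxy-3,6-dimethylbenzoate F8. MeI and K2CO3 in DMF give methyl 4-(benzyloxy)-2-methoxy-3,6-dimethylbenzoate F9, and KOH in hot aqueous DMSO gives 4-(benzyloxy)-2-methoxy-3,6-dimethylbenzoic acid F10.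

Trifluoroacetic anhydride in toluene turns F10 into 4-(benzyloxy)-2-methoxy-3,6-dimethylbenzoic trifluoroacetic anhydride F11. This acylates 13 to methyl 4-{[4-(benzyloxy)-2-methoxy-3,6-dimethylbenzoyl]oxy}-2-methoxy-3,5,6-trimethylbenzoate F12. Hydrogenolysis (H2, Pd/C, EtOAc), now free of any C–Cl bond, gives methyl 4-[(4-hydroxy-2-methoxy-3,6-dimethylbenzoyl)oxy]-2-methoxy-3,5,6-trimethylbenzoate F13. One equivalent of SO2Cl2 (CH2Cl2–Et2O, 0 °C) then chlorinates C5', the only aromatic C–H of the molecule and ortho to the free phenol, to give 21.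

**Further compounds**

F1 | step 5 | methyl 5-formyl-2,4-dihydroxy-3,6-dimethylbenzoate | COC(=O)c1c(C)c(C=O)c(O)c(C)c1O
F2 | step 5 | methyl 2,4-dihydroxy-3,5,6-trimethylbenzoate | COC(=O)c1c(C)c(C)c(O)c(C)c1O
F3 | step 5 | methyl 4-(benzyloxy)-2-hydroxy-3,5,6-trimethylbenzoate | COC(=O)c1c(C)c(C)c(OCc2ccccc2)c(C)c1O
F4 | step 5 | methyl 4-(benzyloxy)-2-methoxy-3,5,6-trimethylbenzoate | COC(=O)c1c(C)c(C)c(OCc2ccccc2)c(C)c1OC
F5 | step 2 | 3-methoxy-2-methyl-3-oxopropanoic acid (racemic) | COC(=O)C(C)C(=O)O
F6 | step 2 | methyl 3-chloro-2-methyl-3-oxopropanoate (racemic) | COC(=O)C(C)C(=O)Cl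
F7 | step 2 | dimethyl 2-acetyl-4-methyl-3-oxopentanedioate (labile epimers and enol forms) | COC(=O)C(C(C)=O)C(=O)C(C)C(=O)OC
F8 | step 12 | methyl 4-(benzyloxy)-2-hydroxy-3,6-dimethylbenzoate | COC(=O)c1c(C)cc(OCc2ccccc2)c(C)c1O
F9 | step 12 | methyl 4-(benzyloxy)-2-methoxy-3,6-dimethylbenzoate | COC(=O)c1c(C)cc(OCc2ccccc2)c(C)c1OC
F10 | step 12 | 4-(benzyloxy)-2-methoxy-3,6-dimethylbenzoic acid | OC(=O)c1c(C)cc(OCc2ccccc2)c(C)c1OC
F11 | step 12 | 4-(benzyloxy)-2-methoxy-3,6-dimethylbenzoic trifluoroacetic anhydride | O=C(OC(=O)C(F)(F)F)c1c(C)cc(OCc2ccccc2)c(C)c1OC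
F12 | step 12 | methyl 4-{[4-(benzyloxy)-2-methoxy-3,6-dimethylbenzoyl]oxy}-2-methoxy-3,5,6-trimethylbenzoate | COC(=O)c1c(C)c(C)c(OC(=O)c2c(C)cc(OCc3ccccc3)c(C)c2OC)c(C)c1OC
F13 | step 12 | methyl 4-[(4-hydroxy-2-methoxy-3,6-dimethylbenzoyl)oxy]-2-methoxy-3,5,6-trimethylbenzoate | COC(=O)c1c(C)c(C)c(OC(=O)c2c(C)cc(O)c(C)c2OC)c(C)c1OC
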